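The route rests on one disconnection: the C14–C1 bond (cembrane numbering), shared by the α-methylene-γ-butyrolactone and the 14-membered carbocycle. Because C1 is allylic to the exocyclic C15=C17 methylene and C14 carries the lactone oxygen, this bond is the γ-adduct of a 2-(methoxycarbonyl)allyl metal and an aldehyde. The precursor is an open-chain, farnesol-derived ω-formyl allylboronate: C14 aldehyde next to a 13-silyloxy centre, a C17 pinacolboronate on a (Z)-enoate with C2 cis to the ester, and the 3,4-epoxide in place. Heating at high dilution closes the macrocycle by allylboration, sets C14 and C1 trans, and lets the borate lactonise. A Mitsunobu acetylation finally inverts C13.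

Key step: step 13

Remark: atoms are numbered as in the cembrane skeleton (C1 lactone β-carbon, C14 lactone carbinol, C13 acetoxy carbon, C3/C4 epoxide, C15/C16/C17 α-carbon, carbonyl and exocyclic methylene). The target is then (1S,3S,4S,13S,14S), with a trans-fused lactone and a 13,14-syn dioxygen pattern. C13 is carried as the 13R epimer on purpose until the last step.

Step 1
Reactants: 1 (2E,6E)-farnesol
Product: 2 (2S,3S)-2,3-epoxyfarnesol
Conditions: Ti(OiPr)4 (cat.), L-(+)-diethyl tartrate (cat.), t-BuOOH, 4 Å molecular sieves, CH2Cl2, −20 °C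
Reagents that add atoms: tert-butyl hydroperoxide, CC(C)(C)OO
Why: Sharpless asymmetric epoxidation reaches only the allylic-alcohol alkene, and the L-(+)-tartrate ligand should deliver oxygen to the face that gives the (2S,3S) epoxide, which becomes the (3S,4S) epoxide of the target.

Step 2
Reactants: 2 (2S,3S)-2,3-epoxyfarnesol
Product: 4 (2S,3S)-2-methyl-2-[(3E)-4,8-dimethylnona-3,7-dien-1-yl]-3-(prop-2-yn-1-yl)oxirane, via epoxy triflate 3 (not isolated)
Conditions: Tf2O, 2,6-lutidine, CH2Cl2, −78 °C; then HC≡CLi (from acetylene and n-BuLi), THF/DMPU, −78 to −30 °C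
Reagents that add atoms: lithium acetylide made from acetylene, C#C; triflic anhydride (atoms only in intermediate 3), O=S(=O)(OS(=O)(=O)C(F)(F)F)C(F)(F)F
Why: SN2 displacement of the primary triflate by the acetylide should be much faster at low temperature than opening of the unactivated trisubstituted epoxide, so C2–C1 is formed without touching the stereocentres.

Step 3
Reactants: 4 epoxy enyne
Product: 6 terminal (E)-enal (C13 aldehyde) of the epoxy enyne, via allylic alcohol 5 (not isolated)
Conditions: SeO2 (cat.), t-BuOOH, salicylic acid (cat.), CH2Cl2, rt; then MnO2, CH2Cl2, rt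
Reagents that add atoms: tert-butyl hydroperoxide (oxygen source, transferred through SeO2), CC(C)(C)OO; selenium dioxide, O=[Se]=O
Why: SeO2 allylic oxidation (ene reaction then [2,3]-sigmatropic shift) is selective for the (E)-methyl group of the terminal trisubstituted alkene, and MnO2 converges the alcohol/aldehyde mixture on the (E)-enal.

Step 4
Reactants: 7 (tributylstannyl)methanol; 8 4-methoxybenzyl chloride
Product: 9 tributyl{[(4-methoxybenzyl)oxy]methyl}stannane
Conditions: NaH, Bu4NI (cat.), THF/DMF, 0 °C to rt
Reagents that add atoms: none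
Why: Williamson ether synthesis of a primary alkoxide with a benzylic chloride gives the hydroxymethyl-anion precursor.

Step 5
Reactants: 6 (E)-enal; 9 tributyl{[(4-methoxybenzyl)oxy]methyl}stannane
Product: 10 C13 carbinol bearing C14H2–OPMB (both C13 epimers)
Conditions: 9, n-BuLi, THF, −78 °C; then 6, −78 °C; aq. NH4Cl
Reagents that add atoms: none
Why: tin–lithium exchange gives the α-alkoxymethyllithium, which adds 1,2 to the enal and installs C14 with its oxygen; excess reagent only deprotonates the terminal alkyne reversibly, and the C13 epimer mixture is erased in the next step.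

Step 6
Reactants: 10 C13 carbinol
Product: 11 α'-(4-methoxybenzyloxy) enone (C13 ketone)
Conditions: Dess–Martin periodinane, NaHCO3, CH2Cl2, 0 °C to rt
Reagents that add atoms: none
Why: Dess–Martin oxidation of the secondary allylic alcohol under buffered neutral conditions should spare the epoxide, the alkyne and the PMB ether.

Step 7
Reactants: 11 enone
Product: 12 (13R)-allylic alcohol
Conditions: (R)-Me-CBS oxazaborolidine [(R)-1-methyl-3,3-diphenyltetrahydro-1H,3H-pyrrolo[1,2-c][1,3,2]oxazaborole] (0.2 equiv), catecholborane, toluene, −78 °C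
Reagents that add atoms: none
Why: in the Corey–Bakshi–Shibata reduction the trisubstituted alkenyl group acts as the large and CH2OPMB as the small substituent, so the (R)-catalyst should give the 13R carbinol (needed as the anti-directing centre in step 13), and catecholborane at −78 °C does not hydroborate the alkyne or alkenes.

Step 8
Reactants: 12 (13R)-allylic alcohol
Product: 13 (13R)-tert-butyldimethylsilyl ether
Conditions: TBSCl, imidazole, DMF, rt
Reagents that add atoms: tert-butyldimethylsilyl chloride, CC(C)(C)[Si](C)(C)Cl
Why: standard silylation of a secondary alcohol under non-acidic conditions gives the bulky, non-chelating α-oxygen substituent wanted for the key step.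

Step 9
Reactants: 13 (13R)-silyl ether with terminal alkyne
Product: 14 methyl ynoate (C16 ester on C15≡C1)
Conditions: n-BuLi, THF, −78 °C; then ClCO2Me, −78 °C; cold aq. NH4Cl quench
Reagents that add atoms: methyl chloroformate, COC(=O)Cl
Why: the acetylenic hydrogen is by far the most acidic, so C-acylation of the lithium acetylide gives the ynoate, and the cold quench avoids γ-deprotonation next to the epoxide.

Step 10
Reactants: 14 methyl ynoate
Product: 16 methyl (Z)-2-[(pinacolboryl)methyl]alk-2-enoate (allylboronate; C2 cis to the ester), via vinylalane 15 (not isolated)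
Conditions: iBu2AlH (DIBAL-H), HMPA, THF, 0 °C; then ICH2Bpin, 0 °C to rt
Reagents that add atoms: 2-(iodomethyl)-4,4,5,5-tetramethyl-1,3,2-dioxaborolane, ICB1OC(C)(C)C(C)(C)O1; diisobutylaluminium hydride (atoms only in intermediate 15), CC(C)C[AlH]CC(C)C
Why: conjugate cis-hydroalumination of the ynoate by the DIBAL-H/HMPA complex puts Al on C15 and H on C1 on the same side, and capture of the vinylalane by the iodomethylboronate (boron ate complex, then 1,2-shift with loss of iodide, a Matteson-type homologation) keeps that geometry.

Step 11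
Reactants: 16 allylboronate
Product: 17 C14 primary alcohol
Conditions: DDQ, CH2Cl2/pH 7 phosphate buffer, 0 °C to rt
Reagents that add atoms: none
Why: oxidative cleavage of the PMB ether by hydride abstraction is selective for the electron-rich benzyl group and, when buffered, should leave the silyl ether, epoxide, trisubstituted alkenes and the electron-poor allylboronate intact.

Step 12
Reactants: 17 C14 primary alcohol
Product: 18 ω-formyl allylboronate (13R α-silyloxy aldehyde)
Conditions: Dess–Martin periodinane, NaHCO3, CH2Cl2, 0 °C; used crude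
Reagents that add atoms: none
Why: buffered Dess–Martin oxidation gives the α-silyloxy aldehyde without base-induced epimerisation at C13, and the ester-substituted allylboronate is too unreactive to add at 0 °C.

Step 13
Reactants: 18 ω-formyl allylboronate
Product: 20 (1S,3S,4S,13R,14S)-13-(tert-butyldimethylsilyloxy) trans-fused α-methylene lactone (13-epi silyl ether of the deacetyl target), via borate ester 19 (not isolated)
Conditions: toluene (2 mM), BHT (cat.), 110 °C, 2–3 d; concentrate, SiO2
Reagents that add atoms: none
Why: The aldehyde oxygen binds the boron of the pinacol allylboronate and C1 (the γ-carbon of the allyl unit) attacks C14 through a closed six-membered chair (Zimmerman–Traxler) transition state with allylic transposition, which creates the C15=C17 methylene and a C14–O–B borate that then acylates on the adjacent methyl ester and expels MeOBpin. The closest known reaction type is the thermal addition of 2-(alkoxycarbonyl)allylboronates to aldehydes that gives α-methylene-γ-butyrolactones, run here intramolecularly at high dilution. The 14-membered carbocycle closes in the C–C bond-forming allyl transfer (end-to-end macrocyclisation of the ω-formyl allylboronate), and the five-membered lactone closes afterwards by 5-exo-trig attack of the C14 oxygen on the ester carbonyl C16. The C14/C1 relationship is set by the alkene geometry: C2 is trans to the CH2B group, sits pseudo-equatorial in the chair and gives the anti adduct, hence the trans-fused lactone; the absolute sense at C14 (S), and with it C1 (S), is set by the 13R silyloxy centre through the Cornforth (polar Felkin–Anh) arrangement, which gives the 13,14-anti adduct. The step needs cyclisation to outrun oligomerisation and must spare the epoxide, the silyl ether and the β,γ-unsaturated aldehyde; 2 mM dilution, the activating α-silyloxy group and the absence of any Lewis or Brønsted acid should secure this, and the configurational stability of the allylboronate preserves the alkene geometry until the bond is formed.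

Step 14
Reactants: 20 13-epi silyl ether lactone
Product: 21 (13R)-13-hydroxy lactone (13-epi deacetyl target)
Conditions: Bu4NF, AcOH (1:1), THF, 0 °C to rt
Reagents that add atoms: none
Why: fluoride cleaves the Si–O bond, and acetic acid buffering should protect the α-methylene lactone from conjugate addition and suppress alkoxide-driven translactonisation.

Step 15
Reactants: 21 (13R)-13-hydroxy lactone
Product: 22 target
Conditions: PPh3, DIAD, AcOH, THF, 0 °C to rt
Reagents that add atoms: acetic acid, CC(=O)O
Why: in the Mitsunobu reaction the C13 alkoxyphosphonium ion is displaced by acetate with SN2 inversion, which converts 13R into the 13S acetate and completes the 13,14-syn pattern.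

Compound list
1 | (2E,6E)-farnesol | OC/C=C(\C)CC/C=C(\C)CCC=C(C)C | starting material
2 | (2S,3S)-2,3-epoxyfarnesol | OC[C@@H]1O[C@@]1(C)CC/C=C(\C)CCC=C(C)C | intermediate
3 | (2S,3S)-2,3-epoxyfarnesyl triflate | O=S(=O)(OC[C@@H]1O[C@@]1(C)CC/C=C(\C)CCC=C(C)C)C(F)(F)F | intermediate (not isolated)
4 | (2S,3S)-2-methyl-2-[(3E)-4,8-dimethylnona-3,7-dien-1-yl]-3-(prop-2-yn-1-yl)oxirane | C#CC[C@@H]1O[C@@]1(C)CC/C=C(\C)CCC=C(C)C | intermediate
5 | terminal (E)-allylic alcohol (C13–OH) of 4 | C#CC[C@@H]1O[C@@]1(C)CC/C=C(\C)CC/C=C(\C)CO | intermediate (not isolated)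
6 | terminal (E)-enal (C13 aldehyde) of 4 | C#CC[C@@H]1O[C@@]1(C)CC/C=C(\C)CC/C=C(\C)C=O | intermediate
7 | (tributylstannyl)methanol | CCCC[Sn](CCCC)(CCCC)CO | starting material
8 | 4-methoxybenzyl chloride | COc1ccc(CCl)cc1 | starting material
9 | tributyl{[(4-methoxybenzyl)oxy]methyl}stannane | CCCC[Sn](CCCC)(CCCC)COCc1ccc(OC)cc1 | intermediate
10 | C13 carbinol with C14H2–OPMB, both C13 epimers | C#CC[C@@H]1O[C@@]1(C)CC/C=C(\C)CC/C=C(\C)C(O)COCc1ccc(OC)cc1 | intermediate
11 | C13 ketone (α'-PMB-oxy enone) | C#CC[C@@H]1O[C@@]1(C)CC/C=C(\C)CC/C=C(\C)C(=O)COCc1ccc(OC)cc1 | intermediate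
12 | (13R)-allylic alcohol | C#CC[C@@H]1O[C@@]1(C)CC/C=C(\C)CC/C=C(\C)[C@@H](O)COCc1ccc(OC)cc1 | intermediate
13 | (13R)-TBS ether | C#CC[C@@H]1O[C@@]1(C)CC/C=C(\C)CC/C=C(\C)[C@@H](O[Si](C)(C)C(C)(C)C)COCc1ccc(OC)cc1 | intermediate
14 | methyl ynoate | COC(=O)C#CC[C@@H]1O[C@@]1(C)CC/C=C(\C)CC/C=C(\C)[C@@H](O[Si](C)(C)C(C)(C)C)COCc1ccc(OC)cc1 | intermediate
15 | α-(diisobutylalumino) enoate, C2 cis to the ester | COC(=O)/C([Al](CC(C)C)CC(C)C)=C\C[C@@H]1O[C@@]1(C)CC/C=C(\C)CC/C=C(\C)[C@@H](O[Si](C)(C)C(C)(C)C)COCc1ccc(OC)cc1 | intermediate (not isolated)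
16 | methyl (Z)-2-[(pinacolboryl)methyl]alk-2-enoate (allylboronate) | COC(=O)/C(CB1OC(C)(C)C(C)(C)O1)=C\C[C@@H]2O[C@@]2(C)CC/C=C(\C)CC/C=C(\C)[C@@H](O[Si](C)(C)C(C)(C)C)COCc1ccc(OC)cc1 | intermediate
17 | allylboronate with free C14 primary alcohol | COC(=O)/C(CB1OC(C)(C)C(C)(C)O1)=C\C[C@@H]2O[C@@]2(C)CC/C=C(\C)CC/C=C(\C)[C@@H](O[Si](C)(C)C(C)(C)C)CO | intermediate
18 | ω-formyl allylboronate (13R α-silyloxy aldehyde) | COC(=O)/C(CB1OC(C)(C)C(C)(C)O1)=C\C[C@@H]2O[C@@]2(C)CC/C=C(\C)CC/C=C(\C)[C@@H](O[Si](C)(C)C(C)(C)C)C=O | intermediate
19 | 14-membered carbocyclic C14 pinacol borate with C1 2-(methoxycarbonyl)vinyl group (1S,13R,14S) | C=C(C(=O)OC)[C@@H]3C[C@@H]2O[C@@]2(C)CC/C=C(\C)CC/C=C(\C)[C@@H](O[Si](C)(C)C(C)(C)C)[C@H]3OB1OC(C)(C)C(C)(C)O1 | intermediate (not isolated)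
20 | (1S,3S,4S,13R,14S)-13-OTBS trans-fused α-methylene lactone | C=C1C(=O)O[C@H]2[C@H]1C[C@@H]1O[C@@]1(C)CC/C=C(\C)CC/C=C(\C)[C@H]2O[Si](C)(C)C(C)(C)C | intermediate
21 | (1S,3S,4S,13R,14S)-13-hydroxy lactone (13-epi deacetyl target) | C=C1C(=O)O[C@H]2[C@H]1C[C@@H]1O[C@@]1(C)CC/C=C(\C)CC/C=C(\C)[C@H]2O | intermediate
22 | target (1S,3S,4S,13S,14S) | C=C1C(=O)O[C@H]2[C@H]1C[C@@H]1O[C@@]1(C)CC/C=C(\C)CC/C=C(\C)[C@@H]2OC(C)=O | target

Total step count: 15. Longest linear sequence: 14 steps (steps 1–3 and 5–15 from farnesol; step 4 is a one-step branch).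

Steps most likely to fail

Step 13. The uncatalysed allyl transfer may be too slow at 2 mM, so that thermal isomerisation or enolisation of the β,γ-unsaturated α-silyloxy aldehyde, or intermolecular oligomerisation, competes; facial control by C13 may also be incomplete in the macrocyclic transition state.

Step 10. Equilibration of the vinylalane through an allenolate may erode the alkene geometry, DIBAL-H may reduce the ester or open the epoxide, and capture by the iodomethylboronate may be sluggish. The fallback builds the same geometry by palladium chemistry from ynoate 14. Syn-hydrostannation (Bu3SnH, Pd(PPh3)4) should give the (E)-α-tributylstannyl enoate F1, and iododestannylation with I2 the (E)-α-iodo enoate F2 with retention. Negishi coupling of F2 with (iodozincio)methyl pinacolboronate, IZnCH2Bpin, under Pd(PPh3)4 returns to allylboronate 16.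

Step 15. Acetate may attack C11 with allylic transposition, the activated allylic alcohol may eliminate to a diene, or displacement at the hindered C13 may not occur. The fallback inverts C13 by oxidation and reduction from alcohol 21. Dess–Martin oxidation should give the C13 enone F3, and Luche reduction (NaBH4, CeCl3·7H2O, MeOH, −78 °C) should deliver hydride anti to the C14–O bond (Felkin–Anh) to give the (13S)-alcohol F4. Acetylation of F4 (Ac2O, pyridine, DMAP) gives 22.

Further compounds
F1 | step 10 | methyl (E)-2-(tributylstannyl)alk-2-enoate | COC(=O)/C([Sn](CCCC)(CCCC)CCCC)=C\C[C@@H]1O[C@@]1(C)CC/C=C(\C)CC/C=C(\C)[C@@H](O[Si](C)(C)C(C)(C)C)COCc1ccc(OC)cc1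
F2 | step 10 | methyl (E)-2-iodoalk-2-enoate | COC(=O)/C(I)=C\C[C@@H]1O[C@@]1(C)CC/C=C(\C)CC/C=C(\C)[C@@H](O[Si](C)(C)C(C)(C)C)COCc1ccc(OC)cc1
F3 | step 15 | C13 enone of the lactone | C=C1C(=O)O[C@H]2[C@H]1C[C@@H]1O[C@@]1(C)CC/C=C(\C)CC/C=C(\C)C2=O
F4 | step 15 | (13S)-13-hydroxy lactone (deacetyl target) | C=C1C(=O)O[C@H]2[C@H]1C[C@@H]1O[C@@]1(C)CC/C=C(\C)CC/C=C(\C)[C@@H]2O
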